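The route rests on cutting the C2–C3 bond of the dihydrofuran ring fused to flavone ring B. C3, the benzylic carbinol carbon, is a former aryl aldehyde carbon, and C2 is the α-carbon of an aryloxyacetone. One L-proline-catalysed intramolecular aldol of 5-bromo-3-prenyl-2-(2-oxopropoxy)benzaldehyde closes that ring and sets both stereocentres (cis, C2 as in the target). Afterwards the acetyl group becomes CMe2OH and C3 is inverted by a Mitsunobu reaction. The bromide para to the ring oxygen is then joined by Negishi coupling to C2 of a zincated 5,7-disilyloxychromone, which brings in rings A and C, and one methanolysis frees all hydroxyl groups.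

Key step: step 5

Remark: the target is taken as drawn, (2S,3S), with the C3 hydroxyl and the C2 side chain trans on the dihydrofuran ring (locants of the 2,3-dihydro-1-benzofuran unit are used throughout), and 5,7-dihydroxychromone is taken as a purchasable chemical.

Step 1
Reactants: 1 5-bromo-2-hydroxybenzaldehyde; 2 allyl bromide
Product: 3 5-bromo-2-(prop-2-enyloxy)benzaldehyde
Conditions: K2CO3, DMF, rt
Reagents that add atoms: none
Why: Williamson ether synthesis, in which the acidic phenol is alkylated at oxygen by the reactive allylic bromide while the aldehyde is inert to carbonate.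

Step 2
Reactants: 3 5-bromo-2-(prop-2-enyloxy)benzaldehyde
Product: 5 5-bromo-2-hydroxy-3-(prop-2-enyl)benzaldehyde, via ortho-dienone 4 (not isolated)
Conditions: N,N-diethylaniline, 190 °C, argon
Reagents that add atoms: none
Why: aromatic Claisen rearrangement, whose [3,3]-shift can only reach the single free ortho position (the other carries the formyl group and the para position carries bromine) before the dienone tautomerises back to the phenol.

Step 3
Reactants: 5 5-bromo-2-hydroxy-3-(prop-2-enyl)benzaldehyde; 6 2-methylbut-2-ene (large excess)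
Product: 7 5-bromo-2-hydroxy-3-(3-methylbut-2-enyl)benzaldehyde
Conditions: second-generation Grubbs catalyst (H2IMes)(PCy3)Cl2Ru=CHPh (3 mol %), CH2Cl2, 40 °C, sealed tube
Reagents that add atoms: none
Why: olefin cross-metathesis with excess 2-methylbut-2-ene turns the terminal allyl group into the prenyl group with loss of propene, the trisubstituted product being inert to further metathesis and the free phenol and aldehyde being tolerated by the ruthenium carbene.

Step 4
Reactants: 7 5-bromo-2-hydroxy-3-(3-methylbut-2-enyl)benzaldehyde; 8 chloroacetone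
Product: 9 5-bromo-3-(3-methylbut-2-enyl)-2-(2-oxopropoxy)benzaldehyde
Conditions: K2CO3, DMF, 0 °C to rt
Reagents that add atoms: none
Why: Williamson O-alkylation with the highly reactive α-chloro ketone, run at or below room temperature and stopped at full conversion so that the base-induced Rap–Stoermer condensation to the 2-acetylbenzofuran does not set in.

Step 5
Reactants: 9 5-bromo-3-(3-methylbut-2-enyl)-2-(2-oxopropoxy)benzaldehyde
Product: 11 1-[(2S,3R)-5-bromo-3-hydroxy-7-(3-methylbut-2-enyl)-2,3-dihydro-1-benzofuran-2-yl]ethanone, via proline enamine 10 (not isolated)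
Conditions: L-proline (30 mol %), DMF, rt
Reagents that add atoms: none
Why: L-Proline condenses with the ketone to give the (E)-enamine 10 on the oxygen-bearing methylene side, whose nucleophilic carbon adds to the neighbouring formyl group while the proline carboxylic acid hydrogen-bonds to the aldehyde oxygen, and hydrolysis of the resulting iminium ion releases 11 and the catalyst. The closest known reaction type is the proline-catalysed intramolecular enolexo aldol reaction of 2-(2-oxopropoxy)benzaldehydes to cis-2-acyl-2,3-dihydrobenzofuran-3-ols, an enamine aldol of the Hajos–Parrish family. The dihydrofuran ring closes in the 5-(enolexo)-exo-trig mode, the C2–C3 bond being the only skeletal bond formed. C2 is controlled by the catalyst, because the acid-directed aldehyde can only reach the enamine face on the side of the carboxyl group (2S with L-proline), and C3 is controlled by the short aryloxy tether, which holds the aryl group next to the ring oxygen in the hydrogen-bonded transition state and so should give the cis alcohol (3R). The step needs the enamine on the OCH2 side and an aldol that stops before loss of water: the aryloxy group favours the more substituted enamine and attack from the methyl side would need a seven-membered ring, the electron-poor aldehyde cannot enolise, and the absence of added base, a modest temperature and direct use of 11 in step 6 hold back elimination to the 2-acetylbenzofuran.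

Step 6
Reactants: 11 1-[(2S,3R)-5-bromo-3-hydroxy-7-(3-methylbut-2-enyl)-2,3-dihydro-1-benzofuran-2-yl]ethanone
Product: 12 (2S,3R)-5-bromo-2-(2-hydroxypropan-2-yl)-7-(3-methylbut-2-enyl)-2,3-dihydro-1-benzofuran-3-ol
Conditions: CeCl3 (anhydrous), MeMgBr, THF, −78 °C; then aq. NH4Cl
Reagents that add atoms: methylmagnesium bromide, C[Mg]Br
Why: organocerium addition to a ketone, in which the weakly basic and strongly oxophilic methylcerium reagent should add faster than it epimerises C2 or triggers retro-aldol cleavage of the β-alkoxide, leaves the aryl bromide and the prenyl group alone at −78 °C and creates no new stereocentre.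

Step 7
Reactants: 12 (2S,3R)-5-bromo-2-(2-hydroxypropan-2-yl)-7-(3-methylbut-2-enyl)-2,3-dihydro-1-benzofuran-3-ol
Product: 14 (2S,3S)-5-bromo-2-(2-hydroxypropan-2-yl)-7-(3-methylbut-2-enyl)-2,3-dihydro-1-benzofuran-3-yl 4-nitrobenzoate, via alkoxyphosphonium salt 13 (not isolated)
Conditions: PPh3, DIAD, 4-nitrobenzoic acid, THF, 0 °C to rt
Reagents that add atoms: 4-nitrobenzoic acid, O=C(O)c1ccc(cc1)[N+](=O)[O-]
Why: Mitsunobu reaction, in which only the secondary benzylic hydroxyl is activated (the tertiary one is too hindered) and is displaced by 4-nitrobenzoate in an SN2 step from the open face opposite the CMe2OH group, inverting C3 to S while C2, no longer next to a carbonyl group, is untouched.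

Step 8
Reactants: 15 5,7-dihydroxy-4H-chromen-4-one
Product: 16 5,7-bis(tert-butyldimethylsilyloxy)-4H-chromen-4-one
Conditions: TBSOTf, 2,6-lutidine, CH2Cl2, 0 °C to rt
Reagents that add atoms: tert-butyldimethylsilyl trifluoromethanesulfonate, CC(C)(C)[Si](C)(C)OS(=O)(=O)C(F)(F)F
Why: silyl ether formation, for which the silyl triflate with a hindered base is strong enough to cap the chelated 5-hydroxyl as well as the 7-hydroxyl, giving non-directing ethers that resist the zinc amide and fall off later with carbonate in methanol.

Step 9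
Reactants: 16 5,7-bis(tert-butyldimethylsilyloxy)-4H-chromen-4-one; 14 (2S,3S)-5-bromo-2-(2-hydroxypropan-2-yl)-7-(3-methylbut-2-enyl)-2,3-dihydro-1-benzofuran-3-yl 4-nitrobenzoate
Product: 18 (2S,3S)-5-[5,7-bis(tert-butyldimethylsilyloxy)-4-oxo-4H-chromen-2-yl]-2-(2-hydroxypropan-2-yl)-7-(3-methylbut-2-enyl)-2,3-dihydro-1-benzofuran-3-yl 4-nitrobenzoate, via chromon-2-ylzinc chloride 17 (not isolated)
Conditions: 16 (2.0 equiv), TMPZnCl·LiCl (1.9 equiv), THF, −30 °C to rt; then 14 (1.0 equiv), Pd(OAc)2 (4 mol %), SPhos (8 mol %), 25 to 40 °C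
Reagents that add atoms: none
Why: C–H zincation followed by Negishi coupling, in which the hindered zinc amide removes the most acidic chromone proton (H2, next to the ring oxygen) and the heteroarylzinc couples with the aryl bromide under neutral conditions that spare the ester, the silyl ethers and the free tertiary alcohol, the chromone being kept in slight excess over the base so that no zinc amide is left to attack the nitroarene.

Step 10
Reactants: 18 (2S,3S)-5-[5,7-bis(tert-butyldimethylsilyloxy)-4-oxo-4H-chromen-2-yl]-2-(2-hydroxypropan-2-yl)-7-(3-methylbut-2-enyl)-2,3-dihydro-1-benzofuran-3-yl 4-nitrobenzoate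
Product: 19 5,7-dihydroxy-2-[(2S,3S)-3-hydroxy-2-(2-hydroxypropan-2-yl)-7-(3-methylbut-2-enyl)-2,3-dihydro-1-benzofuran-5-yl]-4H-chromen-4-one
Conditions: K2CO3, MeOH/THF, 0 °C to rt; work-up with pH 6 buffer
Reagents that add atoms: none
Why: base-mediated methanolysis, in which methoxide cleaves the activated 4-nitrobenzoate at the acyl carbon (so C3 keeps its configuration) and the two aryl silyl ethers at silicon, while the alcohols, the prenyl group and the flavone should be stable to these mild conditions.

Compound list
1 | 5-bromo-2-hydroxybenzaldehyde (5-bromosalicylaldehyde) | O=Cc1cc(Br)ccc1O | starting material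
2 | allyl bromide (3-bromoprop-1-ene) | C=CCBr | starting material
3 | 5-bromo-2-(prop-2-enyloxy)benzaldehyde | C=CCOc1ccc(Br)cc1C=O | intermediate
4 | 3-bromo-6-oxo-5-(prop-2-enyl)cyclohexa-1,3-diene-1-carbaldehyde (racemic ortho-dienone; formed in the flask, not isolated) | O=CC1=CC(Br)=CC(CC=C)C1=O | intermediate
5 | 5-bromo-2-hydroxy-3-(prop-2-enyl)benzaldehyde | C=CCc1cc(Br)cc(C=O)c1O | intermediate
6 | 2-methylbut-2-ene | CC=C(C)C | starting material
7 | 5-bromo-2-hydroxy-3-(3-methylbut-2-enyl)benzaldehyde | CC(C)=CCc1cc(Br)cc(C=O)c1O | intermediate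
8 | chloroacetone (1-chloropropan-2-one) | CC(=O)CCl | starting material
9 | 5-bromo-3-(3-methylbut-2-enyl)-2-(2-oxopropoxy)benzaldehyde | CC(C)=CCc1cc(Br)cc(C=O)c1OCC(C)=O | intermediate
10 | (2S)-1-[(E)-1-[4-bromo-2-formyl-6-(3-methylbut-2-enyl)phenoxy]prop-1-en-2-yl]pyrrolidine-2-carboxylic acid (proline enamine; formed in the flask, not isolated) | CC(C)=CCc1cc(Br)cc(C=O)c1O/C=C(/N1CCC[C@H]1C(=O)O)C | intermediate
11 | 1-[(2S,3R)-5-bromo-3-hydroxy-7-(3-methylbut-2-enyl)-2,3-dihydro-1-benzofuran-2-yl]ethanone (2,3-cis) | CC(C)=CCc1cc(Br)cc2c1O[C@H](C(C)=O)[C@@H]2O | intermediate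
12 | (2S,3R)-5-bromo-2-(2-hydroxypropan-2-yl)-7-(3-methylbut-2-enyl)-2,3-dihydro-1-benzofuran-3-ol (2,3-cis) | CC(C)=CCc1cc(Br)cc2c1O[C@H](C(C)(C)O)[C@@H]2O | intermediate
13 | [(2S,3R)-5-bromo-2-(2-hydroxypropan-2-yl)-7-(3-methylbut-2-enyl)-2,3-dihydro-1-benzofuran-3-yl]oxy(triphenyl)phosphonium 4-nitrobenzoate (formed in the flask, not isolated) | CC(C)=CCc1cc(Br)cc2c1O[C@H](C(C)(C)O)[C@@H]2O[P+](c1ccccc1)(c1ccccc1)c1ccccc1.[O-]C(=O)c1ccc(cc1)[N+](=O)[O-] | intermediate
14 | (2S,3S)-5-bromo-2-(2-hydroxypropan-2-yl)-7-(3-methylbut-2-enyl)-2,3-dihydro-1-benzofuran-3-yl 4-nitrobenzoate (2,3-trans) | CC(C)=CCc1cc(Br)cc2c1O[C@H](C(C)(C)O)[C@H]2OC(=O)c1ccc(cc1)[N+](=O)[O-] | intermediate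
15 | 5,7-dihydroxy-4H-chromen-4-one | O=c1ccoc2cc(O)cc(O)c12 | starting material
16 | 5,7-bis(tert-butyldimethylsilyloxy)-4H-chromen-4-one | O=c1ccoc2cc(O[Si](C)(C)C(C)(C)C)cc(O[Si](C)(C)C(C)(C)C)c12 | intermediate
17 | [5,7-bis(tert-butyldimethylsilyloxy)-4-oxo-4H-chromen-2-yl]zinc chloride, LiCl complex (formed in the flask, not isolated) | Cl[Zn]c1cc(=O)c2c(O[Si](C)(C)C(C)(C)C)cc(O[Si](C)(C)C(C)(C)C)cc2o1.[Li+].[Cl-] | intermediate
18 | (2S,3S)-5-[5,7-bis(tert-butyldimethylsilyloxy)-4-oxo-4H-chromen-2-yl]-2-(2-hydroxypropan-2-yl)-7-(3-methylbut-2-enyl)-2,3-dihydro-1-benzofuran-3-yl 4-nitrobenzoate | CC(C)=CCc1cc(-c2cc(=O)c3c(O[Si](C)(C)C(C)(C)C)cc(O[Si](C)(C)C(C)(C)C)cc3o2)cc2c1O[C@H](C(C)(C)O)[C@H]2OC(=O)c1ccc(cc1)[N+](=O)[O-] | intermediate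
19 | 5,7-dihydroxy-2-[(2S,3S)-3-hydroxy-2-(2-hydroxypropan-2-yl)-7-(3-methylbut-2-enyl)-2,3-dihydro-1-benzofuran-5-yl]-4H-chromen-4-one | CC(C)=CCc1cc(-c2cc(=O)c3c(O)cc(O)cc3o2)cc2c1O[C@H](C(C)(C)O)[C@H]2O | target

Total step count: 10
Longest linear sequence: 9 steps (steps 1 to 7, then 9 and 10, counted from 1); step 8 is a one-step side branch.

Steps most likely to fail

Step 5 (aldol ring closure). Incomplete facial discrimination in the enamine addition, or partial retro-aldol reaction during the reaction time, would lower the enantiomeric purity that every later compound inherits. The fallback sets the absolute configuration by a ketone reduction instead of by the aldol. It sets out from 12 of insufficient enantiomeric purity. Oxidation of the benzylic hydroxyl (Dess–Martin periodinane, NaHCO3, CH2Cl2) should give 5-bromo-2-(2-hydroxypropan-2-yl)-7-(3-methylbut-2-enyl)-1-benzofuran-3(2H)-one F1. In F1, C2 lies α to the ketone and should epimerise readily in the basic medium of a Noyori asymmetric transfer hydrogenation. With RuCl(p-cymene)[(S,S)-TsDPEN] in HCO2H/Et3N at rt, dynamic kinetic resolution is expected to reduce one ketone enantiomer faster, with hydride arriving anti to the C2 substituent. This catalyst gives (S)-1-arylethanols, which corresponds to 3R here because C2 outranks the aryl carbon. The fallback comes back to the route at cis-(2S,3R)-12 as a single enantiomer.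

Step 7 (inversion at C3). Ionisation of the activated benzylic C3–O bond followed by loss of the C2 proton would aromatise the ring to a benzofuran, or the hindered alcohol may resist displacement. The fallback replaces the SN2 inversion by oxidation and hydroxyl-directed reduction and sets out from 12. Oxidation with Dess–Martin periodinane and NaHCO3 in CH2Cl2 at 0 °C, without amine base, should give (2R)-5-bromo-2-(2-hydroxypropan-2-yl)-7-(3-methylbut-2-enyl)-1-benzofuran-3(2H)-one F2. F2 is used cold and at once so that C2 does not enolise; the lability exploited in the fallback for step 5 is the hazard here. Evans–Saksena reduction with Me4NBH(OAc)3 in MeCN/AcOH at −30 °C, in which the tertiary hydroxyl binds boron and delivers hydride to the ketone face it occupies, should give (2S,3S)-5-bromo-2-(2-hydroxypropan-2-yl)-7-(3-methylbut-2-enyl)-2,3-dihydro-1-benzofuran-3-ol F3. Selective acylation of its secondary hydroxyl with 4-nitrobenzoyl chloride and pyridine at 0 °C comes back to the route at 14.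

Step 9 (flavone assembly). Protonolysis of the heteroarylzinc by the tertiary hydroxyl of 14, incomplete or misdirected zincation of 16, or slow oxidative addition into the electron-rich bromide would starve the coupling. The fallback reverses the polarity of the partners and needs no zincation; it sets out from 14. Borylation with B2(OH)4 (Pd(OAc)2, XPhos, KOAc, EtOH, 80 °C) should give [(2S,3S)-2-(2-hydroxypropan-2-yl)-7-(3-methylbut-2-enyl)-3-(4-nitrobenzoyloxy)-2,3-dihydro-1-benzofuran-5-yl]boronic acid F4. An oxidative boron-Heck arylation of chromone 16 at C2, catalysed by divalent palladium (Pd(O2CCF3)2, 1,10-phenanthroline, O2, DMF, 60 °C), then comes back to the route at 18.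

Further compounds
F1 | step 5 | 5-bromo-2-(2-hydroxypropan-2-yl)-7-(3-methylbut-2-enyl)-1-benzofuran-3(2H)-one (C2 epimerising, handled as the racemate) | CC(C)=CCc1cc(Br)cc2c1OC(C(C)(C)O)C2=O
F2 | step 7 | (2R)-5-bromo-2-(2-hydroxypropan-2-yl)-7-(3-methylbut-2-enyl)-1-benzofuran-3(2H)-one | CC(C)=CCc1cc(Br)cc2c1O[C@H](C(C)(C)O)C2=O
F3 | step 7 | (2S,3S)-5-bromo-2-(2-hydroxypropan-2-yl)-7-(3-methylbut-2-enyl)-2,3-dihydro-1-benzofuran-3-ol | CC(C)=CCc1cc(Br)cc2c1O[C@H](C(C)(C)O)[C@H]2O
F4 | step 9 | [(2S,3S)-2-(2-hydroxypropan-2-yl)-7-(3-methylbut-2-enyl)-3-(4-nitrobenzoyloxy)-2,3-dihydro-1-benzofuran-5-yl]boronic acid | CC(C)=CCc1cc(B(O)O)cc2c1O[C@H](C(C)(C)O)[C@H]2OC(=O)c1ccc(cc1)[N+](=O)[O-]
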